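**Retrosynthetic overview**
1. Target 26 ⇐ tert-butyl ester 25 ⇐ germacranolide angelate 24 by Cope rearrangement: this forms C5–C10, sets C5 and C10, and makes the cyclohexane last.
2. 24 ⇐ acyclic hydroxy aldehyde 20: the nucleophilic β-carbon (C7) of a 2-(bromomethyl)acrylate, as its allylchromium, adds to the C6 aldehyde. This one step closes the ten-membered carbocycle and the γ-lactone and sets C6 and C7 under control of C8.
3. 20 ⇐ linear chain: C7=C11 unit by Morita–Baylis–Hillman reaction and SN2′ bromination, C4=C5 by Z-selective Horner–Wadsworth–Emmons olefination, C1=C10 by alkyne carboalumination.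
4. The only stereocentre carried in (C8) comes from glycidyl ether 1. Ring order: ten-membered ring and lactone together, then the six-membered ring by [3,3] shift.

Assumptions: 1 (the 4-methoxybenzyl ether of (S)-glycidol) is bought. Positions are referred to by germacrane/elemane numbering C1–C15 (C6 lactone carbinol, C8 angelate carbinol, C12 lactone carbonyl, C15 carboxyl). This is a paper route; no step has been run.

**Step 1**
Reactants: 1 (2R)-2-{[(4-methoxybenzyl)oxy]methyl}oxirane; 2 lithium acetylide–ethylenediamine complex (LiC≡CH·H2NCH2CH2NH2)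
Product: 3 (2R)-1-[(4-methoxybenzyl)oxy]pent-4-yn-2-ol
Conditions: 2 (1.5 equiv), DMSO, 0 °C → rt; then H2O
Reagents that add atoms: none
Why: SN2 opening of the epoxide at its unsubstituted carbon by the acetylide (epoxide alkynylation); the C8 carbinol centre (R) is carried unchanged from 1.

**Step 2**
Reactants: 3 (2R)-1-[(4-methoxybenzyl)oxy]pent-4-yn-2-ol; 4 oxirane (ethylene oxide)
Product: 6 (2R,4E)-1-[(4-methoxybenzyl)oxy]-4-methylhept-4-ene-2,7-diol, via alkenylalane 5 (not isolated)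
Conditions: Me3Al (3 equiv), Cp2ZrCl2 [(C5H5)2ZrCl2] (0.25 equiv), CH2Cl2, 0 °C → rt; evaporate; n-BuLi, THF, −78 °C; 4, −78 °C → rt; aq. potassium sodium tartrate
Reagents that add atoms: trimethylaluminium, C[Al](C)C
Why: Negishi zirconium-catalysed carboalumination adds Me and Al syn across the alkyne, fixing the E geometry of C1=C10, and the derived lithium alanate opens ethylene oxide with retention at the alkenyl carbon.

**Step 3**
Reactants: 6 (2R,4E)-1-[(4-methoxybenzyl)oxy]-4-methylhept-4-ene-2,7-diol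
Product: 7 (2R,4E)-7-iodo-1-[(4-methoxybenzyl)oxy]-4-methylhept-4-en-2-ol
Conditions: I2, PPh3, imidazole, CH2Cl2, 0 °C
Reagents that add atoms: iodine, II
Why: Appel-type iodination is selective for the primary over the secondary alcohol.

**Step 4**
Reactants: 7 (2R,4E)-7-iodo-1-[(4-methoxybenzyl)oxy]-4-methylhept-4-en-2-ol
Product: 8 tert-butyl({(2R,4E)-7-iodo-1-[(4-methoxybenzyl)oxy]-4-methylhept-4-en-2-yl}oxy)dimethylsilane
Conditions: TBSOTf, 2,6-lutidine, CH2Cl2, −78 °C
Reagents that add atoms: tert-butyldimethylsilyl trifluoromethanesulfonate, CC(C)(C)[Si](C)(C)OS(=O)(=O)C(F)(F)F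
Why: Silyl ether formation on the remaining secondary alcohol under non-nucleophilic conditions that spare the primary iodide.

**Step 5**
Reactants: 9 diphenyl phosphonate (diphenyl phosphite); 10 tert-butyl bromoacetate
Product: 11 tert-butyl (diphenoxyphosphoryl)acetate
Conditions: Et3N, CH2Cl2, 0 °C → rt
Reagents that add atoms: none
Why: Michaelis–Becker-type P-alkylation of the phosphite by the α-bromo ester gives the Ando-type diaryl phosphonoacetate.

**Step 6**
Reactants: 11 tert-butyl (diphenoxyphosphoryl)acetate; 8 tert-butyl({(2R,4E)-7-iodo-1-[(4-methoxybenzyl)oxy]-4-methylhept-4-en-2-yl}oxy)dimethylsilane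
Product: 12 tert-butyl (5E,8R)-8-[(tert-butyldimethylsilyl)oxy]-2-(diphenoxyphosphoryl)-9-[(4-methoxybenzyl)oxy]-6-methylnon-5-enoate (both C2 epimers)
Conditions: NaH, DMSO–THF, rt
Reagents that add atoms: none
Why: SN2 C-alkylation of the stabilised phosphonoacetate carbanion by the primary iodide; the new phosphorus-bearing centre is a mixture that is erased in step 7.

**Step 7**
Reactants: 12 tert-butyl (5E,8R)-8-[(tert-butyldimethylsilyl)oxy]-2-(diphenoxyphosphoryl)-9-[(4-methoxybenzyl)oxy]-6-methylnon-5-enoate; 13 2,2-dimethoxyacetaldehyde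
Product: 14 tert-butyl (2Z,5E,8R)-8-[(tert-butyldimethylsilyl)oxy]-2-(2,2-dimethoxyethylidene)-9-[(4-methoxybenzyl)oxy]-6-methylnon-5-enoate
Conditions: NaH, THF, −78 → 0 °C; 13 dried before use
Reagents that add atoms: none
Why: Ando variant of the Horner–Wadsworth–Emmons olefination: the diaryl phosphonate places the ester cis to the aldehyde-derived carbon, giving the 2Z alkene (CO2tBu cis to C6) needed for a ring-trans C4=C5 bond later.

**Step 8**
Reactants: 14 tert-butyl (2Z,5E,8R)-8-[(tert-butyldimethylsilyl)oxy]-2-(2,2-dimethoxyethylidene)-9-[(4-methoxybenzyl)oxy]-6-methylnon-5-enoate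
Product: 15 tert-butyl (2Z,5E,8R)-8-[(tert-butyldimethylsilyl)oxy]-2-(2,2-dimethoxyethylidene)-9-hydroxy-6-methylnon-5-enoate
Conditions: DDQ, CH2Cl2–pH 7 buffer, 0 °C
Reagents that add atoms: none
Why: Oxidative cleavage of the 4-methoxybenzyl ether by DDQ leaves silyl ether, acetal and alkenes untouched.

**Step 9**
Reactants: 15 tert-butyl (2Z,5E,8R)-8-[(tert-butyldimethylsilyl)oxy]-2-(2,2-dimethoxyethylidene)-9-hydroxy-6-methylnon-5-enoate
Product: 16 tert-butyl (2Z,5E,8R)-8-[(tert-butyldimethylsilyl)oxy]-2-(2,2-dimethoxyethylidene)-6-methyl-9-oxonon-5-enoate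
Conditions: Dess–Martin periodinane, CH2Cl2, rt
Reagents that add atoms: none
Why: Dess–Martin oxidation gives the α-silyloxy aldehyde under non-basic conditions without epimerising C8.

**Step 10**
Reactants: 16 tert-butyl (2Z,5E,8R)-8-[(tert-butyldimethylsilyl)oxy]-2-(2,2-dimethoxyethylidene)-6-methyl-9-oxonon-5-enoate; 17 methyl acrylate
Product: 18 1-tert-butyl 11-methyl (2Z,5E,8R)-8-[(tert-butyldimethylsilyl)oxy]-2-(2,2-dimethoxyethylidene)-9-hydroxy-6-methyl-10-methylideneundec-5-enedioate (both C9 epimers)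
Conditions: DABCO (1 equiv), 17 (excess), MeOH, rt, 3 d
Reagents that add atoms: none
Why: Morita–Baylis–Hillman reaction of the activated α-silyloxy aldehyde; the new carbinol centre forms as a mixture and becomes sp2 in step 11.

**Step 11**
Reactants: 18 1-tert-butyl 11-methyl (2Z,5E,8R)-8-[(tert-butyldimethylsilyl)oxy]-2-(2,2-dimethoxyethylidene)-9-hydroxy-6-methyl-10-methylideneundec-5-enedioate
Product: 19 1-tert-butyl 11-methyl (2Z,5E,8R,9Z)-10-(bromomethyl)-8-[(tert-butyldimethylsilyl)oxy]-2-(2,2-dimethoxyethylidene)-6-methylundeca-5,9-dienedioate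
Conditions: NBS, Me2S, CH2Cl2, 0 °C → rt
Reagents that add atoms: N-bromosuccinimide, O=C1CCC(=O)N1Br
Why: Corey–Kim-type bromination proceeds with SN2′ allylic transposition to the conjugated, thermodynamically preferred (Z)-2-(bromomethyl)enoate.

**Step 12**
Reactants: 19 1-tert-butyl 11-methyl (2Z,5E,8R,9Z)-10-(bromomethyl)-8-[(tert-butyldimethylsilyl)oxy]-2-(2,2-dimethoxyethylidene)-6-methylundeca-5,9-dienedioate
Product: 20 1-tert-butyl 11-methyl (2Z,5E,8R,9Z)-10-(bromomethyl)-8-hydroxy-6-methyl-2-(2-oxoethylidene)undeca-5,9-dienedioate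
Conditions: aq. HF (48%), MeCN–H2O, 0 °C → rt; used crude at once
Reagents that add atoms: water, O
Why: One-pot silyl ether cleavage by HF and acid hydrolysis of the dimethyl acetal (the tert-butyl ester is stable to aqueous HF); immediate use limits Z→E drift of the 4-oxo-enoate.

**Step 13 (key step)**
Reactants: 20 1-tert-butyl 11-methyl (2Z,5E,8R,9Z)-10-(bromomethyl)-8-hydroxy-6-methyl-2-(2-oxoethylidene)undeca-5,9-dienedioate
Product: 22 tert-butyl (3aR,4R,6E,10Z,11aR)-4-hydroxy-6-methyl-3-methylidene-2-oxo-2,3,3a,4,5,8,9,11a-octahydrocyclodeca[b]furan-10-carboxylate, via chromium alkoxide 21 (not isolated)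
Conditions: CrCl2 (6 equiv), THF, rt, slow addition of 20 (final 2 mM); then aq. NH4Cl
Reagents that add atoms: none
Why: Intramolecular Nozaki–Hiyama (Barbier-type) allylation: the allylchromium makes the acrylate β-carbon C7 nucleophilic and it adds to the C6 aldehyde through a chair Zimmerman–Traxler transition state of the equilibrated allylchromium (C8 equatorial, hence 6,7-anti and a trans-lactone once the C6 alkoxide closes onto the methyl ester), while the free C8 hydroxyl, with H8 eclipsing the alkene to avoid A(1,3) strain, is expected to bind the aldehyde-bound chromium and direct attack to the C7 face syn to O8, giving 6R,7R (11aR,3aR).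

**Step 14**
Reactants: 22 tert-butyl (3aR,4R,6E,10Z,11aR)-4-hydroxy-6-methyl-3-methylidene-2-oxo-2,3,3a,4,5,8,9,11a-octahydrocyclodeca[b]furan-10-carboxylate; 23 angelic acid [(2Z)-2-methylbut-2-enoic acid]
Product: 24 tert-butyl (3aR,4R,6E,10Z,11aR)-6-methyl-4-{[(2Z)-2-methylbut-2-enoyl]oxy}-3-methylidene-2-oxo-2,3,3a,4,5,8,9,11a-octahydrocyclodeca[b]furan-10-carboxylate
Conditions: 23, 2,4,6-Cl3C6H2COCl, Et3N, PhMe, rt; then 22, 60 °C
Reagents that add atoms: none
Why: Yamaguchi-type esterification through the preformed mixed anhydride without a nucleophilic catalyst (which would isomerise angelate to tiglate); acylation at oxygen retains C8.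

**Step 15**
Reactants: 24 tert-butyl (3aR,4R,6E,10Z,11aR)-6-methyl-4-{[(2Z)-2-methylbut-2-enoyl]oxy}-3-methylidene-2-oxo-2,3,3a,4,5,8,9,11a-octahydrocyclodeca[b]furan-10-carboxylate
Product: 25 tert-butyl 2-[(3aR,4R,6S,7R,7aR)-6-ethenyl-6-methyl-4-{[(2Z)-2-methylbut-2-enoyl]oxy}-3-methylidene-2-oxooctahydro-1-benzofuran-7-yl]prop-2-enoate
Conditions: PhMe, BHT (cat.), 110 °C
Reagents that add atoms: none
Why: Cope rearrangement ([3,3]-sigmatropic shift) through the chair transition state of the crown conformer of the cyclodeca-1,5-diene (C14 and the C4 ester syn, H5 and H6 anti) forms C5–C10 and gives 10S (vinyl equatorial, methyl axial) and 5R (acrylate equatorial), driven by release of medium-ring strain and assisted by the acceptor on C4.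

**Step 16**
Reactants: 25 tert-butyl 2-[(3aR,4R,6S,7R,7aR)-6-ethenyl-6-methyl-4-{[(2Z)-2-methylbut-2-enoyl]oxy}-3-methylidene-2-oxooctahydro-1-benzofuran-7-yl]prop-2-enoate
Product: 26 2-[(3aR,4R,6S,7R,7aR)-6-ethenyl-6-methyl-4-{[(2Z)-2-methylbut-2-enoyl]oxy}-3-methylidene-2-oxooctahydro-1-benzofuran-7-yl]prop-2-enoic acid (CNP0256928.2)
Conditions: TFA–CH2Cl2 (1:4), 0 °C → rt
Reagents that add atoms: none
Why: Acidolysis of the tert-butyl ester (loss of the tert-butyl cation as isobutene) leaves lactone, angelate and all stereocentres untouched.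

**Compound list**
1 | (2R)-2-{[(4-methoxybenzyl)oxy]methyl}oxirane | COc1ccc(COC[C@H]2CO2)cc1 | starting material
2 | lithium acetylide–ethylenediamine complex | [Li+].[C-]#C.NCCN | starting material
3 | (2R)-1-[(4-methoxybenzyl)oxy]pent-4-yn-2-ol | COc1ccc(COC[C@H](O)CC#C)cc1 | intermediate
4 | oxirane | C1CO1 | starting material
5 | [(1E,4R)-4-[(dimethylalumanyl)oxy]-5-[(4-methoxybenzyl)oxy]-2-methylpent-1-en-1-yl]dimethylalumane | COc1ccc(COC[C@H](O[Al](C)C)C/C(C)=C/[Al](C)C)cc1 | intermediate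
6 | (2R,4E)-1-[(4-methoxybenzyl)oxy]-4-methylhept-4-ene-2,7-diol | COc1ccc(COC[C@H](O)C/C(C)=C/CCO)cc1 | intermediate
7 | (2R,4E)-7-iodo-1-[(4-methoxybenzyl)oxy]-4-methylhept-4-en-2-ol | COc1ccc(COC[C@H](O)C/C(C)=C/CCI)cc1 | intermediate
8 | tert-butyl({(2R,4E)-7-iodo-1-[(4-methoxybenzyl)oxy]-4-methylhept-4-en-2-yl}oxy)dimethylsilane | COc1ccc(COC[C@H](O[Si](C)(C)C(C)(C)C)C/C(C)=C/CCI)cc1 | intermediate
9 | diphenyl phosphonate | O=[PH](Oc1ccccc1)Oc1ccccc1 | starting material
10 | tert-butyl bromoacetate | CC(C)(C)OC(=O)CBr | starting material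
11 | tert-butyl (diphenoxyphosphoryl)acetate | CC(C)(C)OC(=O)CP(=O)(Oc1ccccc1)Oc1ccccc1 | intermediate
12 | tert-butyl (5E,8R)-8-[(tert-butyldimethylsilyl)oxy]-2-(diphenoxyphosphoryl)-9-[(4-methoxybenzyl)oxy]-6-methylnon-5-enoate | COc1ccc(COC[C@H](O[Si](C)(C)C(C)(C)C)C/C(C)=C/CCC(C(=O)OC(C)(C)C)P(=O)(Oc2ccccc2)Oc2ccccc2)cc1 | intermediate
13 | 2,2-dimethoxyacetaldehyde | COC(OC)C=O | starting material
14 | tert-butyl (2Z,5E,8R)-8-[(tert-butyldimethylsilyl)oxy]-2-(2,2-dimethoxyethylidene)-9-[(4-methoxybenzyl)oxy]-6-methylnon-5-enoate | COc1ccc(COC[C@H](O[Si](C)(C)C(C)(C)C)C/C(C)=C/CC/C(C(=O)OC(C)(C)C)=C/C(OC)OC)cc1 | intermediate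
15 | tert-butyl (2Z,5E,8R)-8-[(tert-butyldimethylsilyl)oxy]-2-(2,2-dimethoxyethylidene)-9-hydroxy-6-methylnon-5-enoate | OC[C@H](O[Si](C)(C)C(C)(C)C)C/C(C)=C/CC/C(C(=O)OC(C)(C)C)=C/C(OC)OC | intermediate
16 | tert-butyl (2Z,5E,8R)-8-[(tert-butyldimethylsilyl)oxy]-2-(2,2-dimethoxyethylidene)-6-methyl-9-oxonon-5-enoate | O=C[C@H](O[Si](C)(C)C(C)(C)C)C/C(C)=C/CC/C(C(=O)OC(C)(C)C)=C/C(OC)OC | intermediate
17 | methyl acrylate | C=CC(=O)OC | starting material
18 | 1-tert-butyl 11-methyl (2Z,5E,8R)-8-[(tert-butyldimethylsilyl)oxy]-2-(2,2-dimethoxyethylidene)-9-hydroxy-6-methyl-10-methylideneundec-5-enedioate | C=C(C(=O)OC)C(O)[C@H](O[Si](C)(C)C(C)(C)C)C/C(C)=C/CC/C(C(=O)OC(C)(C)C)=C/C(OC)OC | intermediate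
19 | 1-tert-butyl 11-methyl (2Z,5E,8R,9Z)-10-(bromomethyl)-8-[(tert-butyldimethylsilyl)oxy]-2-(2,2-dimethoxyethylidene)-6-methylundeca-5,9-dienedioate | COC(=O)/C(CBr)=C/[C@H](O[Si](C)(C)C(C)(C)C)C/C(C)=C/CC/C(C(=O)OC(C)(C)C)=C/C(OC)OC | intermediate
20 | 1-tert-butyl 11-methyl (2Z,5E,8R,9Z)-10-(bromomethyl)-8-hydroxy-6-methyl-2-(2-oxoethylidene)undeca-5,9-dienedioate | COC(=O)/C(CBr)=C/[C@H](O)C/C(C)=C/CC/C(C(=O)OC(C)(C)C)=C/C=O | intermediate
21 | dichlorochromium alkoxide (at the C3 oxygen) of tert-butyl (1Z,3R,4R,5R,7E)-3,5-dihydroxy-4-(3-methoxy-3-oxoprop-1-en-2-yl)-7-methylcyclodeca-1,7-diene-1-carboxylate | C/C1=C\CC/C(C(=O)OC(C)(C)C)=C/[C@@H](O[Cr](Cl)Cl)[C@H](C(=C)C(=O)OC)[C@H](O)C1 | intermediate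
22 | tert-butyl (3aR,4R,6E,10Z,11aR)-4-hydroxy-6-methyl-3-methylidene-2-oxo-2,3,3a,4,5,8,9,11a-octahydrocyclodeca[b]furan-10-carboxylate | C/C1=C\CC/C(C(=O)OC(C)(C)C)=C/[C@H]2OC(=O)C(=C)[C@@H]2[C@H](O)C1 | intermediate
23 | angelic acid, (2Z)-2-methylbut-2-enoic acid | C/C=C(/C)C(=O)O | starting material
24 | tert-butyl (3aR,4R,6E,10Z,11aR)-6-methyl-4-{[(2Z)-2-methylbut-2-enoyl]oxy}-3-methylidene-2-oxo-2,3,3a,4,5,8,9,11a-octahydrocyclodeca[b]furan-10-carboxylate | C/C1=C\CC/C(C(=O)OC(C)(C)C)=C/[C@H]2OC(=O)C(=C)[C@@H]2[C@H](OC(=O)/C(C)=C\C)C1 | intermediate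
25 | tert-butyl 2-[(3aR,4R,6S,7R,7aR)-6-ethenyl-6-methyl-4-{[(2Z)-2-methylbut-2-enoyl]oxy}-3-methylidene-2-oxooctahydro-1-benzofuran-7-yl]prop-2-enoate | C=C[C@]1(C)C[C@@H](OC(=O)/C(C)=C\C)[C@H]2C(=C)C(=O)O[C@@H]2[C@H]1C(=C)C(=O)OC(C)(C)C | intermediate
26 | 2-[(3aR,4R,6S,7R,7aR)-6-ethenyl-6-methyl-4-{[(2Z)-2-methylbut-2-enoyl]oxy}-3-methylidene-2-oxooctahydro-1-benzofuran-7-yl]prop-2-enoic acid | C=C[C@]1(C)C[C@@H](OC(=O)/C(C)=C\C)[C@H]2C(=C)C(=O)O[C@@H]2[C@H]1C(=C)C(=O)O | target

**Totals**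
Total step count: 16 (15 on the main line plus the preparation of phosphonate 11).
Longest linear sequence: 15 (steps 1–4 and 6–16).

**Steps most likely to fail**

Step 13 (ten-membered ring closure) is the main risk. Oligomerisation can compete with closure of the medium ring. The sense of induction from C8 and the 6,7-anti preference are predictions, not precedent on this substrate. The free C8 hydroxyl may lactonise onto C12 in place of O6. The oxygen on C8 can be lost from the allylchromium by 1,4-elimination. Divalent chromium may attack the 4-oxo-enoate, and 20 itself is labile. The fallback sets out from 19 and comes back at 22; it replaces the reductively formed allylchromium by an isolable allyltin and closes the ring by Lewis acid through an open transition state, with C8 kept silylated. Bromide 19 is stannylated (Bu3Sn–SnBu3, Pd(PPh3)4, THF) to the allylstannane 1-tert-butyl 11-methyl (2Z,5E,8R,9Z)-8-[(tert-butyldimethylsilyl)oxy]-2-(2,2-dimethoxyethylidene)-6-methyl-10-[(tributylstannyl)methyl]undeca-5,9-dienedioate F1. Hydrolysis of the acetal alone (LiBF4, wet MeCN) gives the stannyl aldehyde F2. BF3·OEt2 in CH2Cl2 at −78 °C under high dilution, followed by mildly acidic work-up to lactonise, gives the silylated germacranolide F3. HF·pyridine then frees the C8 hydroxyl to give 22.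

Step 15 (Cope rearrangement) is the second risk. The temperature needed and the position of the germacrane/elemane equilibrium are not known for this substitution pattern. A second diene conformer would give the C5,C10 bis-epimer, and prolonged heating endangers the angelate. The fallback sets out from 24 and comes back at the target 26 by inverting the order of the last two operations. TFA–CH2Cl2 first cleaves the tert-butyl ester to the germacranolide acid F4. The free acid is then rearranged in PhMe at 80–110 °C; its carboxyl group is a stronger acceptor on C4 and the product is the target itself.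

Step 2 (carboalumination and epoxide opening) is the third risk. The alanate may open ethylene oxide sluggishly in the presence of the aluminium alkoxide and the benzylic ether. The fallback sets out from 3 and comes back at 6, replacing the epoxide opening by a cross-coupling. The same carboalumination is quenched with I2 to give the vinyl iodide (2R,4E)-5-iodo-1-[(4-methoxybenzyl)oxy]-4-methylpent-4-en-2-ol F5. B-alkyl Suzuki–Miyaura coupling with the 9-BBN adduct of tert-butyldimethyl(vinyloxy)silane (PdCl2(dppf), K3PO4, DMF–THF) gives the silyl ether (2R,4E)-7-[(tert-butyldimethylsilyl)oxy]-1-[(4-methoxybenzyl)oxy]-4-methylhept-4-en-2-ol F6. Bu4NF then gives 6.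

**Further compounds**
F1 | step 13 | 1-tert-butyl 11-methyl (2Z,5E,8R,9Z)-8-[(tert-butyldimethylsilyl)oxy]-2-(2,2-dimethoxyethylidene)-6-methyl-10-[(tributylstannyl)methyl]undeca-5,9-dienedioate | COC(=O)/C(C[Sn](CCCC)(CCCC)CCCC)=C/[C@H](O[Si](C)(C)C(C)(C)C)C/C(C)=C/CC/C(C(=O)OC(C)(C)C)=C/C(OC)OC
F2 | step 13 | 1-tert-butyl 11-methyl (2Z,5E,8R,9Z)-8-[(tert-butyldimethylsilyl)oxy]-6-methyl-2-(2-oxoethylidene)-10-[(tributylstannyl)methyl]undeca-5,9-dienedioate | COC(=O)/C(C[Sn](CCCC)(CCCC)CCCC)=C/[C@H](O[Si](C)(C)C(C)(C)C)C/C(C)=C/CC/C(C(=O)OC(C)(C)C)=C/C=O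
F3 | step 13 | tert-butyl (3aS,4R,6E,10Z,11aR)-4-[(tert-butyldimethylsilyl)oxy]-6-methyl-3-methylidene-2-oxo-2,3,3a,4,5,8,9,11a-octahydrocyclodeca[b]furan-10-carboxylate | C/C1=C\CC/C(C(=O)OC(C)(C)C)=C/[C@H]2OC(=O)C(=C)[C@@H]2[C@H](O[Si](C)(C)C(C)(C)C)C1
F4 | step 15 | (3aR,4R,6E,10Z,11aR)-6-methyl-4-{[(2Z)-2-methylbut-2-enoyl]oxy}-3-methylidene-2-oxo-2,3,3a,4,5,8,9,11a-octahydrocyclodeca[b]furan-10-carboxylic acid | C/C1=C\CC/C(C(=O)O)=C/[C@H]2OC(=O)C(=C)[C@@H]2[C@H](OC(=O)/C(C)=C\C)C1
F5 | step 2 | (2R,4E)-5-iodo-1-[(4-methoxybenzyl)oxy]-4-methylpent-4-en-2-ol | COc1ccc(COC[C@H](O)C/C(C)=C/I)cc1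
F6 | step 2 | (2R,4E)-7-[(tert-butyldimethylsilyl)oxy]-1-[(4-methoxybenzyl)oxy]-4-methylhept-4-en-2-ol | COc1ccc(COC[C@H](O)C/C(C)=C/CCO[Si](C)(C)C(C)(C)C)cc1
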